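## Retrosynthetic overview

1. Feature: in the seven-membered ring C5–C6–C7–C8–C9–C10–C4 (or C11), the oxygenated carbons C7 and C9 are 1,3-related and sit between the quaternary carbons C6 (CMe2) and C10. A C7 methyl ketone and a C9 aldehyde therefore share C8 as their only enolisable carbon. Both arms hang 1,3-diaxially from one face of the cyclobutane C4–C5–C11–C10.
2. Late stage: the O9 angelate, the C1 carbonyl (allylic oxidation), the O7 tiglate and the C7 carbinol (anti reduction steered by O9) are removed. This leads back to 9-hydroxylongipin-2-en-7-one.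
3. Key disconnection: breaking C8–C9 (intramolecular aldol) opens the seven-membered ring to a keto aldehyde on a bicyclo[3.1.1]hept-2-ene.
4. Arms: the C5 arm grows from a C5 cyclobutanone by olefination, conjugate reduction, double methylation and MeLi. C9 is made from the C10 methyl that lies syn to O5, by silicon-tethered C–H silylation and oxidation.
5. Ring order: the cyclobutane and the six-membered ring come together from (−)-verbenone and are re-connected once by a photochemical 1,3-shift (step 1). The seven-membered ring is closed last (step 13).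

Key step: step 13

**Numbering and terms.** Longipinane numbering is used from compound 2 onwards.
- C1 is the later ketone, C2=C3 carries Me on C3, and C4 and C11 are the bridgeheads on C3 and C1.
- C5 and C10 are the two one-carbon bridges, and C6–C9 form the four-carbon bridge.
- "Outer face" means the face of the cyclobutane C4–C5–C11–C10 turned away from the C1–C2–C3 bridge.
- "C11 side" and "C4 side" are the two flanks of the seven-membered ring. In the target, O9 stands on the C11 side and O7 on the C4 side (7,9-anti).

**Assumption.** Any shortfall in enantiomeric purity, from commercial 1 or from step 1, is made up by recrystallising diol 6 or p-nitrobenzoate 23.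

## Route

Step 1
Reactants: 1 (1S,5S)-(−)-verbenone
Product: 2 (1R,5S)-chrysanthenone
Conditions: hν (medium-pressure Hg lamp, filter λ > 330 nm), cyclohexane–MeOH 20:1, rt, stopped before full conversion
Reagents that add atoms: none
Why: Photochemical 1,3-alkyl shift of a cyclobutyl enone (verbenone–chrysanthenone rearrangement), in which C10 stays bonded to C11 and moves from the γ- to the α-carbon of the enone (new bond C10–C4), so the untouched C11 centre dictates the new bridgehead C4, while the filter keeps 2 from absorbing and methanol scavenges the achiral ketene leak that could otherwise re-close to racemic material.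

Step 2
Reactants: 2 (1R,5S)-chrysanthenone
Product: 3 (1R,5S,6R)-chrysanthenol (O5 on the outer face, syn to C10)
Conditions: LiAlH4, Et2O, −78 → 0 °C
Reagents that add atoms: none
Why: Hydride reduction of a cyclobutanone, in which the C10 methyl lying under C5 closes the outer face, so hydride enters from the side of the C1–C3 bridge and the C5 hydroxyl is set on the outer face, 1,3-diaxial to that methyl.

Step 3
Reactants: 3 (1R,5S,6R)-chrysanthenol
Product: 5 tricyclic oxasilinane (O5–SiEt2–C9 bridge on the outer face), via diethyl(hydrido)silyl ether 4 (not isolated)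
Conditions: Et2SiH2, [Ir(cod)OMe]2 (cat.), THF, rt; volatiles removed; [Rh(cod)Cl]2 (cat.), Xantphos, norbornene, THF, 100 °C, sealed tube
Reagents that add atoms: diethylsilane, CC[SiH2]CC
Why: Alcohol-directed intramolecular dehydrogenative C–H silylation (the rhodium/Xantphos variant that forms six-membered oxasilacycles at primary δ-C–H bonds), in which only the C10 methyl 1,3-diaxial to O5 can reach the silicon–rhodium centre (this fixes the C10 stereocentre), the alkene lies on the opposite face, and no oxygen radical is formed, so the ring opening expected of a cyclobutyloxyl radical is avoided.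

Step 4
Reactants: 5 tricyclic oxasilinane
Product: 6 C5,C9-diol (both oxygens on the outer face)
Conditions: 30% H2O2, KHCO3, THF–MeOH, 50 °C
Reagents that add atoms: hydrogen peroxide, OO
Why: Tamao–Fleming oxidation turns the C9–Si bond into C9–OH and frees O5, the trisubstituted alkene is inert to basic peroxide, and no stereocentre is touched.

Step 5
Reactants: 6 C5,C9-diol
Product: 7 C9 tert-butyldimethylsilyl ether with free O5
Conditions: TBSCl, imidazole, CH2Cl2, 0 °C
Reagents that add atoms: tert-butyldimethylsilyl chloride, CC(C)(C)[Si](C)(C)Cl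
Why: Chemoselective silylation, because the primary O9 reacts well ahead of the secondary O5, which is flanked by two bridgeheads and by C9 itself.

Step 6
Reactants: 7 C9 silyl ether alcohol
Product: 8 9-(silyloxy)chrysanthenone (C5 ketone, C9H2OTBS on the outer face of C10)
Conditions: Pr4N[RuO4] (cat.), N-methylmorpholine N-oxide, 4 Å sieves, CH2Cl2, rt
Reagents that add atoms: none
Why: Ley–Griffith oxidation, since perruthenate is a two-electron oxidant that takes cyclobutanols to cyclobutanones without C–C cleavage and the neutral medium spares the silyl ether and the acid-sensitive vinylcyclobutane.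

Step 7
Reactants: 8 9-(silyloxy)chrysanthenone; 9 diethyl cyanomethylphosphonate
Product: 10 C5-cyanomethylidene compound (E/Z mixture about C5=C6)
Conditions: NaH, THF, 0 → 50 °C
Reagents that add atoms: diethyl cyanomethylphosphonate 9, CCOP(=O)(CC#N)OCC
Why: Horner–Wadsworth–Emmons olefination, in which the strained, non-enolisable cyclobutanone is a good acceptor for the small phosphonate anion, and the alkene geometry is irrelevant because both isomers converge in step 8.

Step 8
Reactants: 10 C5-cyanomethylidene compound
Product: 11 C5-cyanomethyl compound (arm on the outer face, cis to C9; H5 syn to the C1–C3 bridge)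
Conditions: Cu(OAc)2 (5 mol %), Xantphos (5 mol %), (EtO)2MeSiH, t-BuOH, toluene, rt
Reagents that add atoms: none
Why: Copper hydride conjugate reduction of an α,β-unsaturated nitrile leaves the isolated alkene untouched, and Cu–H can reach C5 only from the bridge side because C9H2OTBS blocks the outer face, so H5 is set syn to the bridge and the arm is pushed onto the outer face.

Step 9
Reactants: 11 C5-cyanomethyl compound
Product: 13 C6-dimethylated nitrile (2-cyanopropan-2-yl arm on C5), via monomethyl nitrile 12 (not isolated)
Conditions: LiN(i-Pr)2, THF, −78 °C, MeI; second charge of LiN(i-Pr)2, −78 → 0 °C, MeI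
Reagents that add atoms: iodomethane, CI
Why: Two successive nitrile-anion alkylations build the quaternary C6, the slim metallated nitrile tolerates the crowded neighbourhood of C9, and C5 is not acidic and keeps its configuration.

Step 10
Reactants: 13 C6-dimethylated nitrile
Product: 15 silyl-protected methyl ketone (3-oxo-2-methylbutan-2-yl arm on C5), via N-lithio ketimine 14 (not isolated)
Conditions: MeLi, Et2O, 0 °C → rt; then AcOH–NaOAc buffer (pH 5), THF–H2O, rt
Reagents that add atoms: methyllithium, [Li]C; water, O
Why: Organolithium addition to a tertiary nitrile without α-hydrogen stops at the ketimine salt, and buffered hydrolysis then gives the C7 methyl ketone without harming the silyl ether or the alkene.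

Step 11
Reactants: 15 silyl-protected methyl ketone
Product: 16 C9 hydroxy C7 ketone
Conditions: Bu4NF, THF, 0 °C → rt
Reagents that add atoms: none
Why: Fluoride desilylation is driven by the Si–F bond, and nothing else in 15 responds to fluoride.

Step 12
Reactants: 16 C9 hydroxy C7 ketone
Product: 17 keto aldehyde (C10 formyl, C5 3-oxo-2-methylbutan-2-yl, both on the outer face)
Conditions: Pr4N[RuO4] (cat.), N-methylmorpholine N-oxide, 4 Å sieves, CH2Cl2, 0 °C; used at once
Reagents that add atoms: none
Why: Ley–Griffith oxidation of the neopentyl primary alcohol stops at the aldehyde under anhydrous conditions, C10 carries no hydrogen, and the neutral medium does not start the aldol early.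

Step 13
Reactants: 17 keto aldehyde
Product: 20 9-hydroxylongipin-2-en-7-one (O9 on the C11 side), via lithium enolate 18 (not isolated), via lithium aldolate 19 (not isolated)
Conditions: LiN(SiMe3)2 (1.1 equiv), THF, −78 °C, slow addition of 17; AcOH/THF quench at −78 °C; C9 epimers separated on silica
Reagents that add atoms: none
Why: LiN(SiMe3)2 takes a proton from C8, the only acidic C–H of 17 (C6 and C10 are quaternary, the formyl group has no α-hydrogen, and the bridgeheads cannot enolise), and enolate 18 adds through C8 to the formyl carbon C9 in a lithium-bridged six-membered array to give aldolate 19, which is an intramolecular aldol addition of a methyl ketone enolate to an aldehyde, a closure type known for seven-membered carbocycles. The ring closes in the 7-(enolendo)-exo-trig mode, a favoured one, because C7=C8 of the enolate ends up inside the new ring and C9=O outside it. The closure is pre-organised, since both arms stand 1,3-diaxial on the outer face of the cyclobutane and the gem-dimethyl group on C6 turns the acetyl group towards C9. The one new stereocentre, C9, depends on which formyl face meets C8, and because the two flanks of the forming ring differ only in C1H2 versus C3(Me)= beyond C11 and C4, the frame is credited with no more than a small bias. The step is therefore asked for conversion rather than selectivity: the epimers are diastereomers, 20 is collected by chromatography, and the other epimer is returned through 17 by base-catalysed retro-aldol equilibration. The chemoselectivity needed is deprotonation ahead of amide addition to the aldehyde, which the neopentyl formyl group and −78 °C secure, and the cold acidic quench freezes 19 before reversal or dehydration.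

Step 14
Reactants: 20 9-hydroxylongipin-2-en-7-one; 21 4-nitrobenzaldehyde
Product: 23 7-hydroxy-9-(4-nitrobenzoyloxy)longipin-2-ene (O7 on the C4 side), via O9 hemiacetal 22 (not isolated)
Conditions: SmI2 (30 mol %, premixed with 21), THF, −10 °C
Reagents that add atoms: 4-nitrobenzaldehyde 21, O=Cc1ccc(cc1)[N+](=O)[O-]
Why: Evans–Tishchenko reduction, in which O9 adds to the aldehyde and the samarium-bound hemiacetal 22 passes its hydride to C7 through a six-membered chelate from the C11 side where O9 stands, so O7 is set on the C4 side (7,9-anti) and O9 leaves the same event capped as the p-nitrobenzoate, which tells the two oxygens apart; the reaction is known to tolerate ketones next to a CMe2 group.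

Step 15
Reactants: 23 7-hydroxy 9-p-nitrobenzoate; 24 tiglic acid
Product: 26 7-tigloyloxy-9-(4-nitrobenzoyloxy)longipin-2-ene, via tiglic trichlorobenzoic anhydride 25 (not isolated)
Conditions: 24, 2,4,6-Cl3C6H2COCl, Et3N, toluene, rt; then 23, DMAP, 60 °C
Reagents that add atoms: tiglic acid 24, C/C=C(\C)C(=O)O
Why: Yamaguchi esterification, in which the acylpyridinium ion from 25 is reactive enough for the neopentyl O7, the E-configured tiglate has no tendency to isomerise, and O9 is already blocked.

Step 16
Reactants: 26 7-tiglate 9-p-nitrobenzoate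
Product: 27 7-tigloyloxy-9-(4-nitrobenzoyloxy)longipin-2-en-1-one
Conditions: CrO3, 3,5-dimethylpyrazole, CH2Cl2, −20 °C
Reagents that add atoms: chromium trioxide, O=[Cr](=O)=O
Why: Allylic oxidation with the CrO3–3,5-dimethylpyrazole complex (the α-pinene-to-verbenone type of conversion) oxidises the ring methylene C1 in preference to the C3 methyl and the bridgehead C4–H, no free hydroxyl is present, and the electron-poor tiglate alkene and the nitroarene are inert.

Step 17
Reactants: 27 enone diester
Product: 28 9-hydroxy-7-tigloyloxylongipin-2-en-1-one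
Conditions: K2CO3 (cat.), MeOH–THF, 0 °C
Reagents that add atoms: none
Why: Chemoselective transesterification, because methoxide attacks the electron-poor p-nitrobenzoate far faster than the conjugated, α-branched tiglate on its neopentyl oxygen, and the trans-1,3 placement of O7 and O9 disfavours acyl migration.

Step 18
Reactants: 28 9-hydroxy 7-tiglate enone; 29 angelic acid
Product: 31 target 9-angeloyloxy-7-tigloyloxylongipin-2-en-1-one, via angelic trichlorobenzoic anhydride 30 (not isolated)
Conditions: 29, 2,4,6-Cl3C6H2COCl, Et3N, toluene, rt; then 28, 80 °C, no DMAP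
Reagents that add atoms: angelic acid 29, C/C=C(/C)C(=O)O
Why: Mixed-anhydride acylation (Yamaguchi reagent used without a nucleophilic catalyst), in which leaving out DMAP shuts the conjugate addition–elimination path by which activated angelates turn into tiglates, so the Z geometry of 29 is carried into 31 and no stereocentre is touched.

## Compound list

1 | (1S,5S)-(−)-verbenone | CC1=CC(=O)[C@H]2C[C@@H]1C2(C)C | starting material
2 | (1R,5S)-chrysanthenone | CC1(C)[C@@H]2CC=C(C)[C@H]1C2=O | intermediate
3 | (1R,5S,6R)-chrysanthenol, O5 on the outer face | CC1(C)[C@@H]2CC=C(C)[C@H]1[C@@H]2O | intermediate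
4 | diethyl(hydrido)silyl ether of 3 | CC1(C)[C@@H]2CC=C(C)[C@H]1[C@@H]2O[SiH](CC)CC | intermediate (not isolated)
5 | oxasilinane, O5–SiEt2–C9 bridge | CC[Si]1(CC)C[C@@]2(C)[C@@H]3CC=C(C)[C@H]2[C@@H]3O1 | intermediate
6 | C5,C9-diol | OC[C@@]1(C)[C@@H]2CC=C(C)[C@H]1[C@@H]2O | intermediate
7 | C9 TBS ether, free O5 | CC(C)(C)[Si](C)(C)OC[C@@]1(C)[C@@H]2CC=C(C)[C@H]1[C@@H]2O | intermediate
8 | 9-(TBS-oxy)chrysanthenone | CC(C)(C)[Si](C)(C)OC[C@@]1(C)[C@@H]2CC=C(C)[C@H]1C2=O | intermediate
9 | diethyl cyanomethylphosphonate | CCOP(=O)(CC#N)OCC | starting material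
10 | C5-cyanomethylidene compound (E/Z mixture) | CC(C)(C)[Si](C)(C)OC[C@@]1(C)[C@@H]2CC=C(C)[C@H]1C2=CC#N | intermediate
11 | C5-cyanomethyl compound | CC(C)(C)[Si](C)(C)OC[C@@]1(C)[C@@H]2CC=C(C)[C@H]1[C@@H]2CC#N | intermediate
12 | monomethyl nitrile (C6 epimers) | CC(C)(C)[Si](C)(C)OC[C@@]1(C)[C@@H]2CC=C(C)[C@H]1[C@@H]2C(C)C#N | intermediate (not isolated)
13 | C6-dimethylated nitrile | CC(C)(C)[Si](C)(C)OC[C@@]1(C)[C@@H]2CC=C(C)[C@H]1[C@@H]2C(C)(C)C#N | intermediate
14 | N-lithio ketimine | CC(C)(C)[Si](C)(C)OC[C@@]1(C)[C@@H]2CC=C(C)[C@H]1[C@@H]2C(C)(C)C(C)=N[Li] | intermediate (not isolated)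
15 | silyl-protected methyl ketone | CC(C)(C)[Si](C)(C)OC[C@@]1(C)[C@@H]2CC=C(C)[C@H]1[C@@H]2C(C)(C)C(C)=O | intermediate
16 | C9 hydroxy C7 ketone | OC[C@@]1(C)[C@@H]2CC=C(C)[C@H]1[C@@H]2C(C)(C)C(C)=O | intermediate
17 | keto aldehyde (key-step precursor) | O=C[C@@]1(C)[C@@H]2CC=C(C)[C@H]1[C@@H]2C(C)(C)C(C)=O | intermediate
18 | lithium enolate of 17 | O=C[C@@]1(C)[C@@H]2CC=C(C)[C@H]1[C@@H]2C(C)(C)C(=C)O[Li] | intermediate (not isolated)
19 | lithium aldolate | [Li]O[C@@H]1CC(=O)C(C)(C)[C@@H]2[C@H]3CC=C(C)[C@@H]2[C@]31C | intermediate (not isolated)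
20 | 9-hydroxylongipin-2-en-7-one (key-step product) | O[C@@H]1CC(=O)C(C)(C)[C@@H]2[C@H]3CC=C(C)[C@@H]2[C@]31C | intermediate
21 | 4-nitrobenzaldehyde | O=Cc1ccc(cc1)[N+](=O)[O-] | starting material
22 | O9 hemiacetal (drawn metal-free, hemiacetal carbon undefined) | OC(O[C@@H]1CC(=O)C(C)(C)[C@@H]2[C@H]3CC=C(C)[C@@H]2[C@]31C)c1ccc(cc1)[N+](=O)[O-] | intermediate (not isolated)
23 | 7-hydroxy-9-(4-nitrobenzoyloxy)longipin-2-ene | O=C(O[C@@H]1C[C@@H](O)C(C)(C)[C@@H]2[C@H]3CC=C(C)[C@@H]2[C@]31C)c1ccc(cc1)[N+](=O)[O-] | intermediate
24 | tiglic acid | C/C=C(\C)C(=O)O | starting material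
25 | tiglic 2,4,6-trichlorobenzoic anhydride | C/C=C(\C)C(=O)OC(=O)c1c(Cl)cc(Cl)cc1Cl | intermediate (not isolated)
26 | 7-tigloyloxy-9-(4-nitrobenzoyloxy)longipin-2-ene | O=C(O[C@@H]1C[C@@H](OC(=O)/C(C)=C/C)C(C)(C)[C@@H]2[C@H]3CC=C(C)[C@@H]2[C@]31C)c1ccc(cc1)[N+](=O)[O-] | intermediate
27 | 7-tigloyloxy-9-(4-nitrobenzoyloxy)longipin-2-en-1-one | O=C(O[C@@H]1C[C@@H](OC(=O)/C(C)=C/C)C(C)(C)[C@@H]2[C@H]3C(=O)C=C(C)[C@@H]2[C@]31C)c1ccc(cc1)[N+](=O)[O-] | intermediate
28 | 9-hydroxy-7-tigloyloxylongipin-2-en-1-one | O[C@@H]1C[C@@H](OC(=O)/C(C)=C/C)C(C)(C)[C@@H]2[C@H]3C(=O)C=C(C)[C@@H]2[C@]31C | intermediate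
29 | angelic acid | C/C=C(/C)C(=O)O | starting material
30 | angelic 2,4,6-trichlorobenzoic anhydride | C/C=C(/C)C(=O)OC(=O)c1c(Cl)cc(Cl)cc1Cl | intermediate (not isolated)
31 | 9-angeloyloxy-7-tigloyloxylongipin-2-en-1-one (CNP0236543.2) | C/C=C(/C)C(=O)O[C@@H]1C[C@@H](OC(=O)/C(C)=C/C)C(C)(C)[C@@H]2[C@H]3C(=O)C=C(C)[C@@H]2[C@]31C | target

## Step count and risks

Total step count: 18. Longest linear sequence: 18 steps (from 1).

**Step 13.**
- What may go wrong: the enolate may meet both faces of the formyl group to a similar extent, and the aldolate may revert during the quench.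
- Fallback (sets out from 17, comes back at 20): 17 is closed as in step 13, but the crude mixture of 20 and 9-epi-9-hydroxylongipin-2-en-7-one F1 is not separated. MsCl/Et3N converts it into the C9 mesylates F2, and DBU eliminates these to longipina-2,8-dien-7-one F3. This erases C9 and makes the C8–C9 bond irreversible. Copper-catalysed enantioselective conjugate borylation (CuCl, NaOt-Bu, a Josiphos-type bisphosphine, B2pin2, MeOH, THF) then puts boron on C9 under catalyst control. That is the fitting tool for two enone faces that an achiral reagent can hardly tell apart. The ligand antipode that attacks from the C11 side is used, and the product is the 9-(pinacolatoboryl)longipin-2-en-7-one F4. Oxidation with NaBO3·4H2O replaces boron by oxygen with retention and gives 20.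

**Step 3.**
- What may go wrong: C–H cleavage at the neopentyl methyl may be too slow, so that silane redistribution, alkene isomerisation or hydrosilylation take over.
- Fallback (bypasses 1–7 and comes back at 8): it sets out from commercial (1R,5S)-(+)-nopinone F5, which is of the same pinene series as 1 and takes its place.
  - MeMgBr adds anti to the CMe2 bridge and gives the tertiary alcohol 2-methylnopinol F6, with OH syn to the bridge.
  - The hypoiodite reaction (PhI(OAc)2, I2, hν, cyclohexane) works here because the alkoxyl radical sits next to the cyclobutane, not on it. 1,5-Hydrogen transfer from the syn methyl closes the cyclic ether F7.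
  - Acylative cleavage (Ac2O, pyridine hydrochloride, heat) gives 9-acetoxy-α-pinene F8.
  - K2CO3/MeOH gives 9-hydroxy-α-pinene F9, and TBSCl/imidazole gives its silyl ether F10.
  - CrO3–3,5-dimethylpyrazole gives 9-(silyloxy)verbenone F11.
  - Irradiation as in step 1 moves C10 suprafacially with retention. The group that was syn to the enone bridge thereby becomes the outer-face group of 8. Loss of configuration at C10 through a stepwise radical path would be corrected by chromatography.

**Step 18.**
- What may go wrong: acylation of the neopentyl O9 may be so slow that Z-to-E isomerisation of the activated acid competes.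
- Fallback (sets out from 28, comes back at 31): the double bond is built after the acylation. 28 is esterified (DCC, DMAP) with the known 2-[bis(2,2,2-trifluoroethoxy)phosphoryl]propanoic acid, an acid with no alkene geometry to lose, to give the O9 phosphonopropionate F12. Still–Gennari olefination (KN(SiMe3)2, 18-crown-6, THF, −78 °C, acetaldehyde) then forms the Z-trisubstituted 2-methylbut-2-enoate, that is 31. The phosphonate C–H is by far the most acidic site, so the enone and the tiglate are left alone.

## Further compounds

F1 | step 13 | 9-epi-9-hydroxylongipin-2-en-7-one (O9 on the C4 side) | O[C@H]1CC(=O)C(C)(C)[C@@H]2[C@H]3CC=C(C)[C@@H]2[C@]31C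
F2 | step 13 | C9 mesylates of 20/F1 (C9 epimers) | CS(=O)(=O)OC1CC(=O)C(C)(C)[C@@H]2[C@H]3CC=C(C)[C@@H]2[C@]31C
F3 | step 13 | longipina-2,8-dien-7-one | C1=CC(=O)C(C)(C)[C@@H]2[C@H]3CC=C(C)[C@@H]2[C@]31C
F4 | step 13 | 9-(pinacolatoboryl)longipin-2-en-7-one (boron on the C11 side) | CC1(C)OB(OC1(C)C)[C@@H]1CC(=O)C(C)(C)[C@@H]2[C@H]3CC=C(C)[C@@H]2[C@]31C
F5 | step 3 | (1R,5S)-(+)-nopinone (commercial) | O=C1CC[C@H]2C[C@@H]1C2(C)C
F6 | step 3 | 2-methylnopinol (pinan-2-ol with OH syn to the CMe2 bridge) | C[C@@]1(O)CC[C@H]2C[C@@H]1C2(C)C
F7 | step 3 | cyclic ether (O bridging the carbinol carbon and the syn methyl carbon) | C[C@@]12CC[C@H]3C[C@@H]1[C@@]3(C)CO2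
F8 | step 3 | 9-acetoxy-α-pinene (CH2OAc syn to the alkene bridge) | CC1=CC[C@H]2C[C@@H]1[C@@]2(C)COC(C)=O
F9 | step 3 | 9-hydroxy-α-pinene | CC1=CC[C@H]2C[C@@H]1[C@@]2(C)CO
F10 | step 3 | 9-(TBS-oxy)-α-pinene | CC1=CC[C@H]2C[C@@H]1[C@@]2(C)CO[Si](C)(C)C(C)(C)C
F11 | step 3 | 9-(TBS-oxy)verbenone | CC1=CC(=O)[C@H]2C[C@@H]1[C@@]2(C)CO[Si](C)(C)C(C)(C)C
F12 | step 18 | O9 2-[bis(2,2,2-trifluoroethoxy)phosphoryl]propanoate of 28 (α-carbon epimers) | CC(C(=O)O[C@@H]1C[C@@H](OC(=O)/C(C)=C/C)C(C)(C)[C@@H]2[C@H]3C(=O)C=C(C)[C@@H]2[C@]31C)P(=O)(OCC(F)(F)F)OCC(F)(F)F
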